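## Analysis of the target

The target is a C40 furanoid carotenoid of the auroxanthin type: two identical bicyclic end groups joined by an all-E polyene from C9 to C9′ with methyl groups on C9, C13, C13′ and C9′. Carotenoid locants are used: ring C1 is CMe2, C3 is CHOH, C5 is C(CH3)O, C6=C7 is the ring olefin, C8 is OCH, the chain runs C9 to C15, and primes mark the second half. Each end group is a 2,5-dihydrofuran (O, C5, C6, C7, C8) fused along C5–C6 to a cyclohexane (C1 to C6), so the sp3 carbon C8 insulates C6=C7 from the heptaene (C9=C10 to C9′=C10′). There are six stereocentres, 3S, 5R, 8R in each half: the C3 hydroxyl is cis to the C5 methyl on the cyclohexane, and the chain on C8 is trans to the C5 methyl across the dihydrofuran. The molecule is C2-symmetric, so one enantiopure end-group unit used twice is enough, but any C8 epimer in it would reappear as diastereomeric carotenoids that are hard to separate. The C8–O bond is allylic to the ring olefin and to the whole polyene; acid ionises it to a polyenyl cation and scrambles C8, and the heptaene is sensitive to light, oxygen and heat. The difficulty is to set C8 next to the chain without acid or an adjacent carbonyl group, and to form seven chain olefins E, the trisubstituted ones included. The strategy rests on the E-trisubstituted olefin C9=C10 (and C9′=C10′) with its methyl on C9 next to C8: it is the imprint of a syn addition of CH3 and a metal across a C8-bound ethynyl group, and C10–C11 is then an sp2–sp2 bond that can be formed with retention.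

## Retrosynthetic reasoning

**15 to 14.** The last operation cuts two O–Si bonds. The C3 and C3′ hydroxyls are masked as tert-butyldimethylsilyl ethers because these survive hydride, Lewis acid and organoaluminium reagents and leave under basic fluoride conditions, which the acid-labile C8–O bonds require.

**14 to two molecules of 7, one of 10 and two of 11.** Four bonds are cut: C9–CH3, C9′–CH3, C10–C11 and C10′–C11′. The cut divides C40 into C14 + C12 + C14 and uses the symmetry, so a single end-group alkyne serves both sides. It makes the hardest olefin (C9=C10, trisubstituted, next to a stereocentre) by a reaction whose mechanism dictates E geometry. Olefination at C11=C12 or C15=C15′ would instead need an ylide or carbanion next to C8 and would give E/Z mixtures. The forward reaction has to add CH3 to C9 and a metal to C10 of 7 in a syn fashion and then couple C10 with both ends of 10 with retention, without ionising the propargylic C8–O bond.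

**10 to 8 and 9.** C11=C12 and C11′=C12′ are cut. The central triene with its two methyl groups is bought as the dialdehyde 8, and each aldehyde carbon (C12, C12′) is extended by one iodine-bearing carbon from 9. The forward reaction must deliver E iodoalkenes at both ends.

**7 to 6.** A C(sp)–Si bond is cut. The terminal alkyne needed for carbometalation is stored as its silyl derivative, because that is the form in which the alkyne is introduced.

**6 to 4 and 5.** The C8–C9 bond is cut next to the ring oxygen. In this polarity C8 is an oxocarbenium carbon stabilised by the ring oxygen and by C6=C7, and C9 is an alkynyl nucleophile. The bis-silylated acetylene 5 is chosen over a monosilylated terminal alkyne because only a silicon-bearing alkyne carbon attacks a cation with formation of a β-silyl-stabilised vinyl cation that collapses cleanly by loss of silicon. This step creates C8; the forward reaction has to favour attack on the face of the planar cation opposite the C5 methyl.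

**4 to 2.** Only the oxidation level at C8 changes: the lactone carbonyl becomes an acetoxy acetal by hydride addition and acetylation of the aluminium lactolate 3 in the same flask. The acetate is the leaving group for the ionisation.

**2 to 1.** An O–Si bond is cut. The natural lactone 1 supplies the whole bicyclic skeleton, the C6=C7 olefin and the C3 and C5 stereocentres with the correct absolute configuration, so no ring and no ring stereocentre has to be built.

## Alternatives that were turned down

**Alternative 1: epoxide opening at C5 and dehydration.**
- Disconnection: the O–C5 bond of the dihydrofuran, with C6=C7 traced back to a tertiary C6 alcohol.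
- Forward key step: in the epoxy diol A1 the C5–C6 epoxide lies syn to the C3 hydroxyl (it could be placed by hydroxyl-directed epoxidation). A sulfonic acid would let the C8 hydroxyl attack C5 with inversion (5-endo opening at the tertiary carbon) to give the cis-fused C6-hydroxy tetrahydrofuran A2. Dehydration of A2 can only go towards C7, because C1 and C5 carry no hydrogen, and would lead to the C3 alcohol of 6.
- For it: C5 is fixed by a stereospecific inversion, and C8 comes from a carbinol whose configuration can be set by a reagent before the ring closes. On control of C8 this is stronger than the chosen route, which relies on a substrate facial bias in step 3.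
- Against it: A1 has four stereocentres (C3, C5, C6, C8) that must be assembled from scratch. The acid step on a tertiary epoxide next to quaternary C1 risks 1,2-shifts and ionisation of the propargylic C8–OH. The dehydration of a tertiary alcohol next to the C5–O bond invites pinacol-type cleavage.
- Comparison: A2 is still at the silylalkyne stage, so the whole end game of the chosen route follows anyway. The chosen route buys C3, C5 and the ring in 1 and reaches the same alkyne in four steps. It gives up the firmer C8 control for that step economy.

**Alternative 2: Baeyer–Villiger oxygen insertion into a fused cyclobutenone.**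
- Disconnection: the C5–O and O–C8 bonds of the butenolide, i.e. an oxygen inserted between C5 and the carbonyl carbon C8.
- Forward key step: a buffered peracid would convert the fused cyclobutenone ketal A3 into the butenolide A4 (3-oxololiolide ethylene ketal). The tertiary C5 migrates in preference to the vinylic C7, with retention and with release of four-ring strain.
- For it: migratory aptitude and retention are dependable, so C5 is transferred intact. The supply is independent of a natural product, and the C3 ketone would give access to either C3 epimer. If 1 or its antipode could not be bought, this would be the stronger plan for the end group.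
- Against it: A4 still needs ketal removal and an axial-selective ketone reduction to become 1, a compound that can be purchased. An enantioselective synthesis of A3 with its quaternary C5 is an unsolved sub-problem. The alternative does not address C8, the alkyne or the polyene.
- Comparison: it is a longer way to 1 followed by the same seven steps. The chosen route puts its effort into the chain and C8, where the difficulty of the target lies.

**Alternative 3: aminocatalytic oxa-Michael–aldol annulation.**
- Disconnection: the O–C8 and C6–C7 bonds, so that the dihydrofuran is assembled from the ketol A5 and the enynal A6.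
- Forward key step: a diarylprolinol silyl ether catalyst with a carboxylic acid would activate A6 as an iminium ion. The tertiary C5 hydroxyl of A5 adds to the β-carbon (O–C8), the enamine closes onto the C6 ketone (C6–C7), and loss of water gives the dihydrofuran A7 with a formyl group on C7.
- For it: it is the most convergent ring construction. It forms both ring bonds, places the alkyne and sets C8 under catalyst control in one operation. In convergency and in C8 control it is stronger than the chosen route.
- Against it: a hindered tertiary alcohol is a poor and reversible oxa-Michael donor, which erodes the selectivity it is meant to deliver. The aldol acceptor is a ketone flanked by two quaternary carbons (C1 and C5). The enynal offers a competing 1,6-acceptor site. A7 carries a formyl group that the target lacks, so a decarbonylation with a stoichiometric rhodium phosphine complex at high temperature would be needed in the presence of an alkyne and an allylic ether. A5 must itself be made enantiopure.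
- Comparison: the chosen route uses only established reaction types, excises nothing, and takes C3 and C5 from 1. It accepts a possibly modest facial selectivity at C8 with a chromatographic separation.

Key step: step 6

Remark: 1 is taken as the natural (−)-(6S,7aR) enantiomer; 1, 5, 8, 9 and 11 are taken as purchased.

## Route

Step 1
Reactants: 1 (−)-loliolide, (6S,7aR)-6-hydroxy-4,4,7a-trimethyl-5,6,7,7a-tetrahydro-1-benzofuran-2(4H)-one
Product: 2 (6S,7aR)-6-(tert-butyldimethylsilyloxy)-4,4,7a-trimethyl-5,6,7,7a-tetrahydro-1-benzofuran-2(4H)-one
Conditions: TBSCl (1.5 equiv), imidazole (3 equiv), DMF, rt → 40 °C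
Reagents that add atoms: tert-butyldimethylsilyl chloride, CC(C)(C)[Si](C)(C)Cl
Why: Imidazole-promoted silylation of the secondary C3 hydroxyl (silyl ether formation) is routine even for this axial alcohol; no stereocentre is touched, and the ether removes the only acidic proton before the hydride, Lewis acid and organoaluminium steps.

Step 2
Reactants: 2 (6S,7aR)-6-(tert-butyldimethylsilyloxy)-4,4,7a-trimethyl-5,6,7,7a-tetrahydro-1-benzofuran-2(4H)-one
Product: 4 (6S,7aR)-6-(tert-butyldimethylsilyloxy)-4,4,7a-trimethyl-2,4,5,6,7,7a-hexahydro-1-benzofuran-2-yl acetate (both C2 epimers), via diisobutylaluminium lactolate 3 (not isolated)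
Conditions: i-Bu2AlH (1.1 equiv), CH2Cl2, −78 °C; then pyridine, DMAP, Ac2O, −78 → 0 °C; filtration through Et3N-deactivated silica
Reagents that add atoms: acetic anhydride, CC(=O)OC(C)=O
Why: i-Bu2AlH adds once to the butenolide carbonyl at −78 °C (1,2-reduction) and the tetrahedral aluminium lactolate 3 is acetylated in the same flask (one-pot reductive acetylation of a lactone), so the lactol never equilibrates with its hydroxy-enal form. The new acetal centre C8 forms as a mixture, which does not matter because it becomes planar in step 3.

Step 3
Reactants: 4 (6S,7aR)-6-(tert-butyldimethylsilyloxy)-4,4,7a-trimethyl-2,4,5,6,7,7a-hexahydro-1-benzofuran-2-yl acetate; 5 bis(trimethylsilyl)acetylene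
Product: 6 tert-butyldimethyl{[(2R,6S,7aR)-4,4,7a-trimethyl-2-[(trimethylsilyl)ethynyl]-2,4,5,6,7,7a-hexahydro-1-benzofuran-6-yl]oxy}silane
Conditions: 5 (3 equiv), TMSOTf (0.2 equiv), CH2Cl2, −78 → −20 °C; Et3N quench at low temperature; chromatography
Reagents that add atoms: bis(trimethylsilyl)acetylene (5), C[Si](C)(C)C#C[Si](C)(C)C
Why: TMSOTf ionises the anomeric, allylic acetate to a planar oxocarbenium ion delocalised over O, C8, C7 and C6, which is attacked at C8 (C6 lies between two quaternary carbons) by a silicon-bearing carbon of 5; loss of Me3Si+ from the β-silyl vinyl cation gives the alkyne and regenerates the silyl triflate (electrophilic substitution of an alkynylsilane, the reaction type of the C-glycosidation of glycals with silylacetylenes). C8 is set by steric approach anti to the C5 methyl group, which places the alkynyl group trans to that methyl (8R); the bias between the CH3 and the ring CH2 on C5 is expected to be modest, and the 8S epimer is to be removed by chromatography here.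

Step 4
Reactants: 6 tert-butyldimethyl{[(2R,6S,7aR)-4,4,7a-trimethyl-2-[(trimethylsilyl)ethynyl]-2,4,5,6,7,7a-hexahydro-1-benzofuran-6-yl]oxy}silane
Product: 7 tert-butyl{[(2R,6S,7aR)-2-ethynyl-4,4,7a-trimethyl-2,4,5,6,7,7a-hexahydro-1-benzofuran-6-yl]oxy}dimethylsilane
Conditions: K2CO3 (0.3 equiv), MeOH, 0 °C → rt
Reagents that add atoms: none
Why: Catalytic methoxide cleaves the C(sp)–Si bond (protodesilylation of an alkynylsilane) while the hindered secondary O–Si bond stays; the conditions are too mild to deprotonate C8, so its configuration is kept.

Step 5
Reactants: 8 (2E,4E,6E)-2,7-dimethylocta-2,4,6-trienedial; 9 iodoform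
Product: 10 (1E,3E,5E,7E,9E)-1,10-diiodo-3,8-dimethyldeca-1,3,5,7,9-pentaene
Conditions: CrCl2 (16 equiv), CHI3 (4 equiv), 1,4-dioxane–THF (6:1), rt, dark; used promptly
Reagents that add atoms: iodoform (9), IC(I)I
Why: Takai olefination: CrCl2 reduces 9 to a geminal dichromium iodo-carbenoid that adds to each aldehyde, and anti elimination of the β-oxido chromium species gives the E iodoalkene at both ends; the dioxane-rich solvent favours E, and the three olefins of 8 are not touched.

Step 6
Reactants: 7 tert-butyl{[(2R,6S,7aR)-2-ethynyl-4,4,7a-trimethyl-2,4,5,6,7,7a-hexahydro-1-benzofuran-6-yl]oxy}dimethylsilane (2.4 equiv); 11 trimethylaluminium; 10 (1E,3E,5E,7E,9E)-1,10-diiodo-3,8-dimethyldeca-1,3,5,7,9-pentaene (1 equiv)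
Product: 14 (3S,5R,8R,3′S,5′R,8′R)-auroxanthin bis(tert-butyldimethylsilyl) ether, via alkenyldimethylalane 12 (not isolated), via alkenylzinc chloride 13 (not isolated)
Conditions: AlMe3 (3 equiv per 7), Cp2ZrCl2 (0.2 equiv per 7), H2O (1.5 equiv per 7), CH2Cl2, −30 °C; volatiles removed in vacuo below 0 °C; ZnCl2 (1.1 equiv per 7), THF, 0 °C; 10, Pd(PPh3)4 (0.1 equiv), THF, 0 °C → rt, dark; aq. potassium sodium tartrate/NaHCO3 at 0 °C
Reagents that add atoms: trimethylaluminium (11), C[Al](C)C
Why: Cp2ZrCl2 and AlMe3, activated by the (MeAlO)n formed from the added water, give a methylzirconocene cation paired with an aluminate, which adds CH3–Zr across C9≡C10 of 7 through a four-centre transition state, syn, with the metal on the terminal C10 and the methyl on C9; zirconium-to-aluminium exchange then gives the E alkenylalane 12 and returns the catalyst. ZnCl2 converts 12 into the alkenylzinc chloride 13, and zerovalent palladium inserts into each C–I bond of 10 with retention, takes the alkenyl group from zinc and reductively eliminates, twice, forming C10–C11 and C10′–C11′. The closest known reaction type is the zirconium-catalysed methylalumination of terminal alkynes followed by palladium-catalysed Negishi coupling with alkenyl iodides, the standard construction of E-trisubstituted olefins in polyenes. No ring closes and no stereocentre is created; C8 and C8′ are carried through because neither a carbonyl group nor a cation is generated next to them. The step needs regioselectivity (CH3 to C9), which the branched, oxygen-bearing C8 reinforces by keeping the metal at the unhindered terminus, and syn stereospecificity, which is inherent in the concerted carbometalation and fixes 9E and 9′E. It also needs chemoselectivity against ionisation of the propargylic, allylic C8–O bond by AlMe3: the water-accelerated protocol lets the addition run at −30 °C, and excess AlMe3 is pumped off before the coupling so that methyl transfer to palladium does not compete. The stereoretentive coupling keeps the all-E geometry of 10, and the cold basic work-up removes the aluminium and zinc Lewis acids before they can epimerise the now doubly allylic C8 of 14.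

Step 7
Reactants: 14 (3S,5R,8R,3′S,5′R,8′R)-auroxanthin bis(tert-butyldimethylsilyl) ether
Product: 15 (3S,5R,8R,3′S,5′R,8′R)-5,8:5′,8′-diepoxy-5,8,5′,8′-tetrahydro-β,β-carotene-3,3′-diol (the target)
Conditions: Bu4NF (6 equiv), THF, 0 °C → rt, argon, dark; neutral aqueous work-up
Reagents that add atoms: none
Why: Fluoride cleaves both O–Si bonds (formation of the strong Si–F bond) under basic, non-acidic conditions, under which the doubly allylic C8–O bonds and the heptaene should be stable; no stereocentre is involved.

## Compound list

1 | (−)-loliolide, (6S,7aR)-6-hydroxy-4,4,7a-trimethyl-5,6,7,7a-tetrahydro-1-benzofuran-2(4H)-one | O=C1C=C2C(C)(C)C[C@H](O)C[C@@]2(C)O1 | starting material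
2 | (6S,7aR)-6-(tert-butyldimethylsilyloxy)-4,4,7a-trimethyl-5,6,7,7a-tetrahydro-1-benzofuran-2(4H)-one | O=C1C=C2C(C)(C)C[C@H](O[Si](C)(C)C(C)(C)C)C[C@@]2(C)O1 | intermediate
3 | diisobutylaluminium lactolate of 2 (not isolated) | CC(C)C[Al](CC(C)C)OC1C=C2C(C)(C)C[C@H](O[Si](C)(C)C(C)(C)C)C[C@@]2(C)O1 | intermediate
4 | (6S,7aR)-6-(tert-butyldimethylsilyloxy)-4,4,7a-trimethyl-2,4,5,6,7,7a-hexahydro-1-benzofuran-2-yl acetate, both C2 epimers | CC(=O)OC1C=C2C(C)(C)C[C@H](O[Si](C)(C)C(C)(C)C)C[C@@]2(C)O1 | intermediate
5 | bis(trimethylsilyl)acetylene | C[Si](C)(C)C#C[Si](C)(C)C | starting material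
6 | tert-butyldimethyl{[(2R,6S,7aR)-4,4,7a-trimethyl-2-[(trimethylsilyl)ethynyl]-2,4,5,6,7,7a-hexahydro-1-benzofuran-6-yl]oxy}silane | C[Si](C)(C)C#C[C@H]1C=C2C(C)(C)C[C@H](O[Si](C)(C)C(C)(C)C)C[C@@]2(C)O1 | intermediate
7 | tert-butyl{[(2R,6S,7aR)-2-ethynyl-4,4,7a-trimethyl-2,4,5,6,7,7a-hexahydro-1-benzofuran-6-yl]oxy}dimethylsilane | C#C[C@H]1C=C2C(C)(C)C[C@H](O[Si](C)(C)C(C)(C)C)C[C@@]2(C)O1 | intermediate
8 | (2E,4E,6E)-2,7-dimethylocta-2,4,6-trienedial | O=C/C(C)=C/C=C/C=C(C)/C=O | starting material
9 | iodoform | IC(I)I | starting material
10 | (1E,3E,5E,7E,9E)-1,10-diiodo-3,8-dimethyldeca-1,3,5,7,9-pentaene | I/C=C/C(C)=C/C=C/C=C(C)/C=C/I | intermediate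
11 | trimethylaluminium | C[Al](C)C | starting material
12 | (E)-alkenyldimethylalane from 7, aluminium on C10 and methyl on C9 (not isolated) | C[Al](C)/C=C(\C)[C@H]1C=C2C(C)(C)C[C@H](O[Si](C)(C)C(C)(C)C)C[C@@]2(C)O1 | intermediate
13 | (E)-alkenylzinc chloride from 12 (not isolated) | Cl[Zn]/C=C(\C)[C@H]1C=C2C(C)(C)C[C@H](O[Si](C)(C)C(C)(C)C)C[C@@]2(C)O1 | intermediate
14 | (3S,5R,8R,3′S,5′R,8′R)-auroxanthin bis(tert-butyldimethylsilyl) ether | CC(/C=C/C=C(\C)[C@H]1C=C2C(C)(C)C[C@H](O[Si](C)(C)C(C)(C)C)C[C@@]2(C)O1)=C\C=C\C=C(C)\C=C\C=C(/C)[C@H]1C=C2C(C)(C)C[C@H](O[Si](C)(C)C(C)(C)C)C[C@@]2(C)O1 | intermediate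
15 | (3S,5R,8R,3′S,5′R,8′R)-5,8:5′,8′-diepoxy-5,8,5′,8′-tetrahydro-β,β-carotene-3,3′-diol | CC(/C=C/C=C(\C)[C@H]1C=C2C(C)(C)C[C@H](O)C[C@@]2(C)O1)=C\C=C\C=C(C)\C=C\C=C(/C)[C@H]1C=C2C(C)(C)C[C@H](O)C[C@@]2(C)O1 | target

## Step count and least certain steps

Total step count: 7. Longest linear sequence: 6 steps (steps 1, 2, 3, 4, 6, 7); step 5 is a one-step branch.

**Step 6 (key step).**
- Most likely failure: AlMe3 or the cationic zirconium species ionises the propargylic, allylic C8–O bond before or during carbometalation, which opens the ring or epimerises C8.
- Also possible: coordination of the ring oxygen to aluminium erodes the regioselectivity, and residual Lewis acid epimerises the doubly allylic C8 of the product during the coupling.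
- Fallback: set out from 7 and keep the same two bonds, but form them under basic conditions. Copper-catalysed methylboration (CuCl, Xantphos, NaOt-Bu, B2pin2, MeI, THF, rt) adds boron to C10 and, through the alkenylcopper, methyl to C9 in a syn fashion. This should give the pinacol (E)-alkenylboronate F1. A twofold Suzuki–Miyaura coupling of F1 with 10 (Pd(PPh3)4, aqueous K3PO4, THF, rt, dark) returns to the route at 14.

**Step 3.**
- Most likely failure: low facial discrimination in the attack on the planar oxocarbenium ion, because the two faces differ only by CH3 against the ring CH2 on C5. Reversible re-ionisation of the product under the silyl triflate would further level the C8 epimers.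
- Fallback: set out from 4 and move the stereocontrol from the substrate to a catalyst. Ethynyltrimethylsilane is added as its monovalent copper acetylide under a chiral bis(oxazoline) or pyridine-bis(oxazoline) ligand (Cu(MeCN)4PF6, ligand, i-Pr2NEt, TMSOTf, Et2O, −20 °C). This is the known ligand-controlled alkynylation of cyclic oxocarbenium ions. Both antipodes of the ligand would be tried, since the matched one cannot be predicted. The product is 6, where the route is rejoined; this fallback makes no new compound (F0).

**Step 5.**
- Most likely failure: incomplete E selectivity accumulated over two olefinations, and isomerisation or decomposition of the light-sensitive bis-iodide during isolation.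
- Fallback: set out from 8 and fix the geometry by hydrometalation. A twofold Colvin rearrangement with lithiated trimethylsilyldiazomethane (Me3SiCHN2, LiN(i-Pr)2, THF, −78 °C → rt) should give (3E,5E,7E)-3,8-dimethyldeca-3,5,7-triene-1,9-diyne F2. Syn hydrozirconation of both alkynes with Cp2Zr(H)Cl (THF, rt) gives the bis(alkenylzirconocene chloride) F3, which is not isolated. Iodine at 0 °C cleaves both C–Zr bonds with retention and returns to the route at 10.

**Step 7.**
- Most likely failure: slow cleavage of the two hindered axial silyl ethers, so that the polyene is exposed to basic fluoride for long enough to isomerise or degrade.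
- Fallback: set out from 7 and remove the protecting group before the chain exists. Bu4NF in THF should give the hydroxy alkyne F4. Step 6 is then run with one further equivalent of AlMe3 per alkyne, which first converts the hydroxyl into the dimethylaluminium alkoxide F5. Methylalumination gives the alkenylalane alkoxide F6, ZnCl2 gives the alkenylzinc alkoxide F7, and coupling with 10 gives the bis(dimethylaluminium alkoxide) F8; none of these is isolated. Aqueous potassium sodium tartrate hydrolyses the O–Al bonds and the route is rejoined at 15.

## Further compounds

F1 | step 6 | pinacol (E)-alkenylboronate from 7, boron on C10 and methyl on C9 | CC1(C)OB(/C=C(\C)[C@H]2C=C3C(C)(C)C[C@H](O[Si](C)(C)C(C)(C)C)C[C@@]3(C)O2)OC1(C)C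
F0 | step 3 | none | none
F2 | step 5 | (3E,5E,7E)-3,8-dimethyldeca-3,5,7-triene-1,9-diyne | C#C/C(C)=C/C=C/C=C(C)/C#C
F3 | step 5 | bis(alkenylzirconocene chloride) from F2, zirconium on C11 and C11′ (not isolated) | Cl[Zr](C1C=CC=C1)(C1C=CC=C1)/C=C/C(C)=C/C=C/C=C(C)/C=C/[Zr](Cl)(C1C=CC=C1)C1C=CC=C1
F4 | step 7 | (2R,6S,7aR)-2-ethynyl-4,4,7a-trimethyl-2,4,5,6,7,7a-hexahydro-1-benzofuran-6-ol | C#C[C@H]1C=C2C(C)(C)C[C@H](O)C[C@@]2(C)O1
F5 | step 7 | dimethylaluminium alkoxide of F4 (not isolated) | C#C[C@H]1C=C2C(C)(C)C[C@H](O[Al](C)C)C[C@@]2(C)O1
F6 | step 7 | (E)-alkenyldimethylalane from F5 (not isolated) | C[Al](C)/C=C(\C)[C@H]1C=C2C(C)(C)C[C@H](O[Al](C)C)C[C@@]2(C)O1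
F7 | step 7 | (E)-alkenylzinc chloride from F6 (not isolated) | Cl[Zn]/C=C(\C)[C@H]1C=C2C(C)(C)C[C@H](O[Al](C)C)C[C@@]2(C)O1
F8 | step 7 | bis(dimethylaluminium alkoxide) of 15 (not isolated) | CC(/C=C/C=C(\C)[C@H]1C=C2C(C)(C)C[C@H](O[Al](C)C)C[C@@]2(C)O1)=C\C=C\C=C(C)\C=C\C=C(/C)[C@H]1C=C2C(C)(C)C[C@H](O[Al](C)C)C[C@@]2(C)O1
A1 | alternative 1 | C8 carbinol with the C5–C6 epoxide syn to the C3 hydroxyl and a (trimethylsilyl)ethynyl group on C8 | C[Si](C)(C)C#C[C@H](O)C[C@]12O[C@@]1(C)C[C@@H](O)CC2(C)C
A2 | alternative 1 | cis-fused C6-hydroxy tetrahydrofuran (5,8-epoxy-7,8-dihydro-3,6-diol) with a (trimethylsilyl)ethynyl group on C8 | C[Si](C)(C)C#C[C@H]1C[C@@]2(O)C(C)(C)C[C@H](O)C[C@@]2(C)O1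
A3 | alternative 2 | fused cyclobutenone, 2,2,6-trimethylbicyclo[4.2.0]oct-1(8)-ene-4,7-dione 4-(ethylene ketal), C5 methyl at the ring fusion | CC1(C)CC2(OCCO2)C[C@@]3(C)C(=O)C=C13
A4 | alternative 2 | 3-oxololiolide ethylene ketal (butenolide, 5R) | O=C1C=C2C(C)(C)CC3(OCCO3)C[C@@]2(C)O1
A5 | alternative 3 | (2R,4S)-4-(tert-butyldimethylsilyloxy)-2-hydroxy-2,6,6-trimethylcyclohexanone | O=C1C(C)(C)C[C@H](O[Si](C)(C)C(C)(C)C)C[C@@]1(C)O
A6 | alternative 3 | (E)-5-(trimethylsilyl)pent-2-en-4-ynal | C[Si](C)(C)C#C/C=C/C=O
A7 | alternative 3 | C7-formyl C8-(trimethylsilylethynyl) dihydrofuran, C3 tert-butyldimethylsilyl ether | C[Si](C)(C)C#C[C@H]1C(C=O)=C2C(C)(C)C[C@H](O[Si](C)(C)C(C)(C)C)C[C@@]2(C)O1
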